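**Plan**
- Retrosynthesis: the pyranone (ring C) is cut at O1–C2 and C2–C3, so C2 is a one-carbon unit added late to a 2-hydroxydeoxybenzoin, whose C4 carbonyl is traced back to a silyl-protected carbinol.
- Ring A is then cut completely, at C4a–C8a, C5–C6 and C8–C8a. It is a fully differentiated phloroglucinol (O on C5, C7 and C8a, methyl on C6, carbon on C4a), and this 1,3,5-oxygen pattern maps onto a 3-benzyloxy-2-methylcyclobutenone (C6, C7, C8, C8a) and a methoxyalkyne (C4a, C5).
- The alkyne is cut at C4–C4a into lithium methoxyacetylide and the arylacetaldehyde that carries ring B and C3.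
- Forward: ring B is bought (methoxyeugenol), the C3–C4–C4a–C5 chain is joined by acetylide addition, ring A arises in the benzannulation, ring C closes by formylative condensation, and hydrogenolysis frees both phenols.
- Stereochemistry: the target has none. The single carbinol centre on the way is made racemic and is erased on oxidation to C4=O.

Key step: step 8

Assumption: the target is achiral (no stereocentre, no stereogenic double bond), so the requirement of a single enantiomer is met by the constitution alone and racemic intermediates are acceptable.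

**Route**

Step 1
Reactants: 1 acetyl chloride; 2 1-ethoxypropyne
Product: 4 3-ethoxy-2-methylcyclobut-2-en-1-one, via ketene 3 (not isolated)
Conditions: Et3N, Et2O, 0 °C → rt (slow addition of 1)
Reagents that add atoms: none
Why: Triethylamine dehydrochlorinates acetyl chloride to ketene, which the electron-rich ynol ether traps in a regioselective thermal [2+2] cycloaddition (carbonyl carbon to the methyl-bearing alkyne carbon), the standard entry to 3-alkoxycyclobutenones.

Step 2
Reactants: 4 3-ethoxy-2-methylcyclobut-2-en-1-one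
Product: 5 2-methylcyclobutane-1,3-dione (present as its enol, 3-hydroxy-2-methylcyclobut-2-en-1-one)
Conditions: 1 M aq. HCl, THF, rt
Reagents that add atoms: water, O
Why: Acid-catalysed hydrolysis of the vinylogous ester (addition–elimination at C3) should free the symmetrical, strongly acidic enol, so the following O-alkylation has no regiochemical question.

Step 3
Reactants: 5 2-methylcyclobutane-1,3-dione
Product: 6 3-(benzyloxy)-2-methylcyclobut-2-en-1-one
Conditions: BnOH, PPh3, DIAD, THF, 0 °C → rt
Reagents that add atoms: benzyl alcohol, OCc1ccccc1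
Why: Mitsunobu O-alkylation, in which the vinylogous acid protonates the betaine and its oxygen displaces the oxyphosphonium of benzyl alcohol, should give the benzyl vinylogous ester without C-alkylation.

Step 4
Reactants: 7 4-allyl-2,6-dimethoxyphenol
Product: 8 5-allyl-2-(benzyloxy)-1,3-dimethoxybenzene
Conditions: BnBr, K2CO3, acetone, reflux
Reagents that add atoms: benzyl bromide, BrCc1ccccc1
Why: Williamson etherification of the acidic 2,6-dimethoxyphenol; benzyl is chosen so that this group and the ring A benzyl ether leave together in the last step.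

Step 5
Reactants: 8 5-allyl-2-(benzyloxy)-1,3-dimethoxybenzene
Product: 9 2-[4-(benzyloxy)-3,5-dimethoxyphenyl]acetaldehyde
Conditions: O3, CH2Cl2, −78 °C (indicator end-point); then PPh3, −78 °C → rt; used crude
Reagents that add atoms: ozone, [O-][O+]=O
Why: Ozonolysis with reductive work-up should cleave only the terminal allyl C=C at −78 °C when ozone is stopped at the end-point, leaving the trialkoxyarene untouched.

Step 6
Reactants: 9 2-[4-(benzyloxy)-3,5-dimethoxyphenyl]acetaldehyde; 10 chloroacetaldehyde dimethyl acetal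
Product: 12 1-[4-(benzyloxy)-3,5-dimethoxyphenyl]-4-methoxybut-3-yn-2-ol (racemic), via lithium methoxyacetylide 11 (not isolated)
Conditions: 10, n-BuLi/Et2NH (LiNEt2, 3 equiv per 10), THF, 0 °C; then 9, −78 °C; H2O quench
Reagents that add atoms: none
Why: Twofold β-elimination of the chloroacetal (methanol, then HCl) and deprotonation give the lithium alkoxyacetylide, which adds 1,2 to the aldehyde (acetylide addition); the carbinol centre forms racemic, which is acceptable because it becomes C4=O.

Step 7
Reactants: 12 1-[4-(benzyloxy)-3,5-dimethoxyphenyl]-4-methoxybut-3-yn-2-ol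
Product: 13 tert-butyl({1-[4-(benzyloxy)-3,5-dimethoxyphenyl]-4-methoxybut-3-yn-2-yl}oxy)dimethylsilane (racemic)
Conditions: TBSCl, imidazole, DMF, rt
Reagents that add atoms: tert-butyldimethylsilyl chloride, CC(C)(C)[Si](C)(C)Cl
Why: Standard silylation under basic conditions should leave the acid-sensitive ynol ether intact and remove the free hydroxyl that would otherwise capture the ketene in the next step.

Step 8
Reactants: 6 3-(benzyloxy)-2-methylcyclobut-2-en-1-one; 13 tert-butyl({1-[4-(benzyloxy)-3,5-dimethoxyphenyl]-4-methoxybut-3-yn-2-yl}oxy)dimethylsilane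
Product: 18 5-(benzyloxy)-2-{2-[4-(benzyloxy)-3,5-dimethoxyphenyl]-1-[(tert-butyldimethylsilyl)oxy]ethyl}-3-methoxy-4-methylphenol (racemic), via vinylketene 14 (not isolated), via 4-vinylcyclobutenone 15 (not isolated), via dienylketene 16 (not isolated), via cyclohexadienone 17 (not isolated)
Conditions: toluene, sealed tube, 110 → 140 °C
Reagents that add atoms: none
Why: Heating should open cyclobutenone 6 by 4π-electrocyclic cleavage to vinylketene 14, whose ketene unit adds [2+2] to the ynol ether to give 15 (C4a–C8a and C5–C6 formed); 15 opens again to dienylketene 16, which closes to dienone 17 and tautomerises to phenol 18. The closest known reaction is the Danheiser benzannulation of cyclobutenones with alkoxyalkynes to resorcinol monoethers. Ring A closes by a thermal disrotatory 6π-electrocyclisation that forms C8–C8a. No stereocentre is created, and the silyloxy carbon stays racemic. The step needs one regiochemical outcome in the [2+2], namely bonding of the ketene carbonyl carbon to the alkyne carbon β to the methoxy group; the polarisation of the ynol ether (nucleophilic β-carbon) against the electrophilic ketene carbon secures it, so C8a–OH, C5–OMe, C6–Me, C7–OBn and C8–H are each placed without ambiguity. A methyl ynol ether is used because it cannot fragment by retro-ene reaction at the temperature required.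

Step 9
Reactants: 18 5-(benzyloxy)-2-{2-[4-(benzyloxy)-3,5-dimethoxyphenyl]-1-[(tert-butyldimethylsilyl)oxy]ethyl}-3-methoxy-4-methylphenol
Product: 19 5-(benzyloxy)-2-{2-[4-(benzyloxy)-3,5-dimethoxyphenyl]-1-hydroxyethyl}-3-methoxy-4-methylphenol (racemic)
Conditions: TBAF, AcOH, THF, 0 °C → rt; used without acidic contact
Reagents that add atoms: none
Why: Buffered fluoride desilylation should cleave the benzylic silyl ether while the benzyl and methyl aryl ethers are inert, the buffer keeping the medium from ionising the electron-rich benzylic alcohol.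

Step 10
Reactants: 19 5-(benzyloxy)-2-{2-[4-(benzyloxy)-3,5-dimethoxyphenyl]-1-hydroxyethyl}-3-methoxy-4-methylphenol
Product: 20 1-[4-(benzyloxy)-6-hydroxy-2-methoxy-3-methylphenyl]-2-[4-(benzyloxy)-3,5-dimethoxyphenyl]ethan-1-one
Conditions: activated MnO2, CH2Cl2, rt
Reagents that add atoms: none
Why: Activated manganese dioxide oxidises benzylic alcohols selectively, and the product is stabilised as a hydrogen-bonded o-hydroxyaryl ketone, so the phenol should need no protection.

Step 11
Reactants: 20 1-[4-(benzyloxy)-6-hydroxy-2-methoxy-3-methylphenyl]-2-[4-(benzyloxy)-3,5-dimethoxyphenyl]ethan-1-one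
Product: 22 7-(benzyloxy)-3-[4-(benzyloxy)-3,5-dimethoxyphenyl]-5-methoxy-6-methyl-4H-chromen-4-one, via enaminone 21 (not isolated)
Conditions: DMF-DMA, toluene, 100 °C
Reagents that add atoms: N,N-dimethylformamide dimethyl acetal, COC(OC)N(C)C
Why: Condensation of the deoxybenzoin methylene with the amide acetal gives the enaminone, and the only free ortho hydroxyl adds 6-endo (oxa-Michael) with loss of dimethylamine to close the pyranone, the standard deoxybenzoin route to isoflavones.

Step 12
Reactants: 22 7-(benzyloxy)-3-[4-(benzyloxy)-3,5-dimethoxyphenyl]-5-methoxy-6-methyl-4H-chromen-4-one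
Product: 23 7-hydroxy-3-(4-hydroxy-3,5-dimethoxyphenyl)-5-methoxy-6-methyl-4H-chromen-4-one
Conditions: H2 (1 atm), 10% Pd/C, EtOAc–MeOH, rt
Reagents that add atoms: none
Why: Catalytic hydrogenolysis of the two benzyl aryl ethers under mild conditions, stopped after two equivalents of hydrogen, should leave the methyl ethers and the chromone C2=C3 bond intact.

**Compound list**

1 | acetyl chloride | CC(=O)Cl | starting material
2 | 1-ethoxypropyne | CCOC#CC | starting material
3 | ketene | C=C=O | intermediate
4 | 3-ethoxy-2-methylcyclobut-2-en-1-one | CCOC1=C(C)C(=O)C1 | intermediate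
5 | 2-methylcyclobutane-1,3-dione (enol form, 3-hydroxy-2-methylcyclobut-2-en-1-one) | CC1=C(O)CC1=O | intermediate
6 | 3-(benzyloxy)-2-methylcyclobut-2-en-1-one | CC1=C(OCc2ccccc2)CC1=O | intermediate
7 | 4-allyl-2,6-dimethoxyphenol | C=CCc1cc(OC)c(O)c(OC)c1 | starting material
8 | 5-allyl-2-(benzyloxy)-1,3-dimethoxybenzene | C=CCc1cc(OC)c(OCc2ccccc2)c(OC)c1 | intermediate
9 | 2-[4-(benzyloxy)-3,5-dimethoxyphenyl]acetaldehyde | O=CCc1cc(OC)c(OCc2ccccc2)c(OC)c1 | intermediate
10 | chloroacetaldehyde dimethyl acetal | COC(CCl)OC | starting material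
11 | lithium methoxyacetylide | [Li]C#COC | intermediate
12 | 1-[4-(benzyloxy)-3,5-dimethoxyphenyl]-4-methoxybut-3-yn-2-ol (racemic) | COC#CC(O)Cc1cc(OC)c(OCc2ccccc2)c(OC)c1 | intermediate
13 | tert-butyl({1-[4-(benzyloxy)-3,5-dimethoxyphenyl]-4-methoxybut-3-yn-2-yl}oxy)dimethylsilane (racemic) | COC#CC(Cc1cc(OC)c(OCc2ccccc2)c(OC)c1)O[Si](C)(C)C(C)(C)C | intermediate
14 | 3-(benzyloxy)-2-methylbuta-1,3-dien-1-one (vinylketene) | C=C(OCc1ccccc1)C(C)=C=O | intermediate
15 | 4-[1-(benzyloxy)ethenyl]-2-{2-[4-(benzyloxy)-3,5-dimethoxyphenyl]-1-[(tert-butyldimethylsilyl)oxy]ethyl}-3-methoxy-4-methylcyclobut-2-en-1-one (diastereomer mixture) | C=C(OCc1ccccc1)C1(C)C(OC)=C(C(Cc2cc(OC)c(OCc3ccccc3)c(OC)c2)O[Si](C)(C)C(C)(C)C)C1=O | intermediate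
16 | (3E)-5-(benzyloxy)-2-{2-[4-(benzyloxy)-3,5-dimethoxyphenyl]-1-[(tert-butyldimethylsilyl)oxy]ethyl}-3-methoxy-4-methylhexa-1,3,5-trien-1-one (benzyloxyvinyl group cis to the ketene carbon) | C=C(OCc1ccccc1)/C(C)=C(OC)\C(=C=O)C(Cc1cc(OC)c(OCc2ccccc2)c(OC)c1)O[Si](C)(C)C(C)(C)C | intermediate
17 | 5-(benzyloxy)-2-{2-[4-(benzyloxy)-3,5-dimethoxyphenyl]-1-[(tert-butyldimethylsilyl)oxy]ethyl}-3-methoxy-4-methylcyclohexa-2,4-dien-1-one (racemic) | O=C1CC(OCc2ccccc2)=C(C)C(OC)=C1C(Cc1cc(OC)c(OCc2ccccc2)c(OC)c1)O[Si](C)(C)C(C)(C)C | intermediate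
18 | 5-(benzyloxy)-2-{2-[4-(benzyloxy)-3,5-dimethoxyphenyl]-1-[(tert-butyldimethylsilyl)oxy]ethyl}-3-methoxy-4-methylphenol (racemic) | COc1cc(CC(O[Si](C)(C)C(C)(C)C)c2c(O)cc(OCc3ccccc3)c(C)c2OC)cc(OC)c1OCc1ccccc1 | intermediate
19 | 5-(benzyloxy)-2-{2-[4-(benzyloxy)-3,5-dimethoxyphenyl]-1-hydroxyethyl}-3-methoxy-4-methylphenol (racemic) | COc1cc(CC(O)c2c(O)cc(OCc3ccccc3)c(C)c2OC)cc(OC)c1OCc1ccccc1 | intermediate
20 | 1-[4-(benzyloxy)-6-hydroxy-2-methoxy-3-methylphenyl]-2-[4-(benzyloxy)-3,5-dimethoxyphenyl]ethan-1-one | COc1cc(CC(=O)c2c(O)cc(OCc3ccccc3)c(C)c2OC)cc(OC)c1OCc1ccccc1 | intermediate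
21 | 1-[4-(benzyloxy)-6-hydroxy-2-methoxy-3-methylphenyl]-2-[4-(benzyloxy)-3,5-dimethoxyphenyl]-3-(dimethylamino)prop-2-en-1-one (alkene geometry not defined) | COc1cc(C(=CN(C)C)C(=O)c2c(O)cc(OCc3ccccc3)c(C)c2OC)cc(OC)c1OCc1ccccc1 | intermediate
22 | 7-(benzyloxy)-3-[4-(benzyloxy)-3,5-dimethoxyphenyl]-5-methoxy-6-methyl-4H-chromen-4-one | COc1cc(-c2coc3cc(OCc4ccccc4)c(C)c(OC)c3c2=O)cc(OC)c1OCc1ccccc1 | intermediate
23 | 7-hydroxy-3-(4-hydroxy-3,5-dimethoxyphenyl)-5-methoxy-6-methyl-4H-chromen-4-one | COc1cc(-c2coc3cc(O)c(C)c(OC)c3c2=O)cc(OC)c1O | target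

**Step count**

Total: 12 steps. Longest linear sequence: 9 steps (steps 4–7, then 8–12); the cyclobutenone branch (steps 1–3) joins at step 8.

**Steps most likely to fail**

Step 8. The vinylogous-ester cyclobutenone is stabilised by its donor oxygen and may open slowly. At the temperature then needed, the ynol ether may be consumed in other ways. The new, very electron-rich phenol may also lose silanol from its benzylic position (o-quinone methide formation and collapse to a stilbene) or be acylated by unreacted vinylketene. The fallback sets out from alkyne 13 and returns at phenol 18, generating the same vinylketene near 0 °C instead of thermally. Benzyl alcohol would be added (catalytic NaH, THF) to commercial ethyl 2-methylbuta-2,3-dienoate to give ethyl 3-(benzyloxy)-2-methylbut-2-enoate F1. Saponification (LiOH) would give 3-(benzyloxy)-2-methylbut-2-enoic acid F2, and oxalyl chloride would convert this into 3-(benzyloxy)-2-methylbut-2-enoyl chloride F3. Slow addition of F3 to 13 and Et3N at 0 °C → rt would form vinylketene 14 by 1,4-dehydrochlorination and trap it as 15. Compound 15 should go on to 18 at about 80 °C, well below the temperature of the direct route.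

Step 6. The acetylide solution also holds lithium methoxide and diethylamine, so the arylacetaldehyde may be enolised and self-condense before it is attacked. The fallback sets out from aldehyde 9 and returns at alcohol 12, replacing the aldehyde by an acyl donor that cannot undergo aldol reaction. Pinnick oxidation would give 2-[4-(benzyloxy)-3,5-dimethoxyphenyl]acetic acid F4. Coupling with N,O-dimethylhydroxylamine would give 2-[4-(benzyloxy)-3,5-dimethoxyphenyl]-N-methoxy-N-methylacetamide F5. Acylation of lithium methoxyacetylide 11 with F5 would give 1-[4-(benzyloxy)-3,5-dimethoxyphenyl]-4-methoxybut-3-yn-2-one F6, and 1,2-reduction (DIBAL-H, CH2Cl2, −78 °C) would return 12.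

Step 9. Once desilylated, the benzylic alcohol sits ortho to a free phenol on a ring with three oxygens. It may ionise through an o-quinone methide and dehydrate to the stilbene during work-up, chromatography or the oxidation. The fallback sets out from phenol 18 and returns at ketone 20, masking the phenol so that no quinone methide can form. MOMCl/i-Pr2NEt would give tert-butyl{1-[4-(benzyloxy)-2-methoxy-6-(methoxymethoxy)-3-methylphenyl]-2-[4-(benzyloxy)-3,5-dimethoxyphenyl]ethoxy}dimethylsilane F7. TBAF would give 1-[4-(benzyloxy)-2-methoxy-6-(methoxymethoxy)-3-methylphenyl]-2-[4-(benzyloxy)-3,5-dimethoxyphenyl]ethan-1-ol F8. Dess–Martin oxidation would give 1-[4-(benzyloxy)-2-methoxy-6-(methoxymethoxy)-3-methylphenyl]-2-[4-(benzyloxy)-3,5-dimethoxyphenyl]ethan-1-one F9. Mild acid methanolysis (HCl, MeOH) at the robust ketone stage would remove the MOM group and give 20.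

**Further compounds**

F1 | step 8 | ethyl 3-(benzyloxy)-2-methylbut-2-enoate | CCOC(=O)C(C)=C(C)OCc1ccccc1
F2 | step 8 | 3-(benzyloxy)-2-methylbut-2-enoic acid | OC(=O)C(C)=C(C)OCc1ccccc1
F3 | step 8 | 3-(benzyloxy)-2-methylbut-2-enoyl chloride | ClC(=O)C(C)=C(C)OCc1ccccc1
F4 | step 6 | 2-[4-(benzyloxy)-3,5-dimethoxyphenyl]acetic acid | OC(=O)Cc1cc(OC)c(OCc2ccccc2)c(OC)c1
F5 | step 6 | 2-[4-(benzyloxy)-3,5-dimethoxyphenyl]-N-methoxy-N-methylacetamide | CON(C)C(=O)Cc1cc(OC)c(OCc2ccccc2)c(OC)c1
F6 | step 6 | 1-[4-(benzyloxy)-3,5-dimethoxyphenyl]-4-methoxybut-3-yn-2-one | COC#CC(=O)Cc1cc(OC)c(OCc2ccccc2)c(OC)c1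
F7 | step 9 | tert-butyl{1-[4-(benzyloxy)-2-methoxy-6-(methoxymethoxy)-3-methylphenyl]-2-[4-(benzyloxy)-3,5-dimethoxyphenyl]ethoxy}dimethylsilane (racemic) | COc1cc(CC(O[Si](C)(C)C(C)(C)C)c2c(OCOC)cc(OCc3ccccc3)c(C)c2OC)cc(OC)c1OCc1ccccc1
F8 | step 9 | 1-[4-(benzyloxy)-2-methoxy-6-(methoxymethoxy)-3-methylphenyl]-2-[4-(benzyloxy)-3,5-dimethoxyphenyl]ethan-1-ol (racemic) | COc1cc(CC(O)c2c(OCOC)cc(OCc3ccccc3)c(C)c2OC)cc(OC)c1OCc1ccccc1
F9 | step 9 | 1-[4-(benzyloxy)-2-methoxy-6-(methoxymethoxy)-3-methylphenyl]-2-[4-(benzyloxy)-3,5-dimethoxyphenyl]ethan-1-one | COc1cc(CC(=O)c2c(OCOC)cc(OCc3ccccc3)c(C)c2OC)cc(OC)c1OCc1ccccc1
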